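A gap of 0.3 percentage points opened my reckoning. It was the difference in L between the teal and ochre flasks at 3.00 min. That is about the scatter of 0.3 points, though ochre held 1.62 times teal's charge of Z. In these flasks Z gives L and X, and I counted in fractions of the Z charged.

| setting | teal | ochre | epsilon | delta |
|---|---|---|---|---|
| Z | 0.074 M | 0.12 M | 0.053 M | 0.053 M |
| remark | run made earlier | run made earlier |  |  |
| time |  |  | 3.0 min | 5.0 min |

| run | time / min | L / % | Z / % |
|---|---|---|---|
| teal | 0.200 | 16.1 | 70.7 |
| teal | 0.667 | 35.2 | 31.6 |
| teal | 1.00 | 40.0 | 18.4 |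
| teal | 1.50 | 39.3 | 8.0 |
| teal | 2.50 | 34.4 | 2.1 |
| teal | 3.00 | 31.9 | 0.6 |
| ochre | 0.200 | 15.9 | 70.2 |
| ochre | 0.667 | 35.0 | 31.6 |
| ochre | 1.00 | 39.2 | 17.6 |
| ochre | 1.50 | 39.7 | 7.6 |
| ochre | 2.50 | 34.2 | 1.9 |
| ochre | 3.00 | 31.6 | 0.6 |

(readings scatter by 0.3 percentage points)

- the numbers in the tables scatter by 0.3 percentage points (one standard deviation)

- which of the two there is more of at the end, epsilon (L / X)
- which of the two there is more of at the end, delta (L / X)
- final L, as a percentage of the Z charged, in epsilon
- final L, as a percentage of the Z charged, in delta

The first setting was the charge. By hand, if each step is first order, the fractions at a given time do not depend on it. The two runs behaved that way, so I read 31.8% of L for epsilon at 3.0 min. Still, epsilon's charge lies 1.40 times below teal's, outside the range tried.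

The second setting was the time, and delta runs 2.00 min past the last reading. Taking the means of both runs, L fell from 39.5% at 1.50 min to 31.8% at 3.00 min. The logarithm of that ratio over the interval came to 0.146 min⁻¹. This is my tail rate, the apparent first-order constant of L's fall. Teal alone gave 0.139 min⁻¹ and ochre alone 0.152 min⁻¹. It is an apparent rate, and the mean reading of Z still stood at 7.80% at the start of that interval. Integrating the fall from 3.0 min to 5.0 min gave me 23.7% of L for delta. X was not read, but the part that was neither Z nor L at 3.00 min was 67.6%, more than L, so, counting that part as X, I put X ahead in both epsilon and delta.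

The forecast also put X ahead, with 31.8% and 20.3% of L, the second lower than mine, holding that “L is converting onward, presumably to X”.

Delta gave 27.3% of L and epsilon 31.8%, with X ahead at 59.8% and 51.5%. The scheme was this.

    Z → D (k = 0.00850 s⁻¹)
    L ⇌ X (K = 2.40, k = 0.0130 s⁻¹)
    Z → L (k = 0.0160 s⁻¹)
    D → L (k = 0.0210 s⁻¹)
    Z ⇌ J (K = 3.60, k = 0.00470 s⁻¹)

My delta figure fell 3.6 points low. With the undoing of X into L made one-way, delta minus epsilon came to −12 points, against −4.5 points in the flasks as they ran. Between epsilon at 3.0 min and delta at 5.0 min, which had the same charge of Z, L fell at an average apparent rate of 0.0770 min⁻¹, about half my tail rate. Carried from 3.0 min to 8.0 min in epsilon, the tail rate gave 15.3%, and epsilon read at that time held 26.8%.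

The earlier runs and the new flask were computed with constants of no real substance.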